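**Plan**

1. Retrosynthetic cuts: both C4–C8 interflavan bonds (flavan-4-yl cation plus ring-A carbon C8); the C5–O bond of the middle unit, which is carried as a second epicatechin until the dimer stage; and, in the catechin unit, the aryl ether bond O1–C8a followed by C4–C4a.
2. Enabling feature: in ring A of the catechin unit, C8a is ortho to C4a and meta to the oxygens on C5 and C7, and O1 sits on C2, three carbons from C4a. A fluorine on C8a therefore acidifies C4a–H for lithiation, is not shut down by resonance donation from the two oxygens, and is displaced by the C2 alkoxide through a six-membered transition state.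
3. Lower unit, forward: 1,3-bis(benzyloxy)-5-fluorobenzene is lithiated and opens an erythro silyloxy epoxide (C4–C4a); O-3 is benzylated, O-2 is freed, and ring C closes by SNAr (O1–C8a) to penta-O-benzylcatechin.
4. Upper part, forward: two penta-O-benzylepicatechins are joined 4β→8; the lower unit is oxidised to its 4-ketone, whose peri carbonyl singles out the 5-benzyl ether for removal (OH → OTf → H); the ketone is reduced to the C4 leaving group, the catechin unit is attached, and global hydrogenolysis finishes.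
5. Stereochemistry: C2/C3 of the catechin unit come from a Sharpless kinetic resolution (ring closure with retention at C2 turns the erythro alcohol into the 2,3-trans chroman); C2/C3 of the two upper units come from (−)-epicatechin; both C4 centres arise by attack on the C4 cation trans to the 3-benzyloxy group.

Key step: step 8

Remark: α/β are used in the usual flavan sense (the 2-aryl group of each 2R unit is α), so 4β means trans to the 3-oxygen of the 2,3-cis units.
Remark: alcohol 26 is drawn as the expected 3,4-cis epimer; its C4 epimer would serve equally, because step 19 passes through the planar cation of salt 27.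
Remark: each flavan-4-yl cation is listed as the ion pair with the counter-ion of the reagent that generates it (the hydroquinolate of DDQ, triflate, or hydroxytrifluoroborate).

**Route**

Step 1
Reactants: 1 1,3,5-trifluorobenzene
Product: 2 1,3-bis(benzyloxy)-5-fluorobenzene
Conditions: BnOH (2.1 equiv), NaH (2.2 equiv), NMP, 0 → 90 °C
Reagents that add atoms: benzyl alcohol, OCc1ccccc1
Why: Two successive SNAr displacements of fluoride by benzyloxide, each C–F being activated inductively by its two meta substituents, should stop at the bis-ether because the alkoxide is limiting and the third displacement is the slowest.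

Step 2
Reactants: 3 3,4-bis(benzyloxy)benzaldehyde
Product: 4 rac-1-[3,4-bis(benzyloxy)phenyl]prop-2-en-1-ol
Conditions: vinylmagnesium bromide, THF, −78 → 0 °C; aq. NH4Cl
Reagents that add atoms: vinylmagnesium bromide, C=C[Mg]Br
Why: Grignard 1,2-addition to the aldehyde should give the racemic aryl vinyl carbinol needed for the resolution.

Step 3
Reactants: 4 rac-1-[3,4-bis(benzyloxy)phenyl]prop-2-en-1-ol
Product: 5 (R)-[3,4-bis(benzyloxy)phenyl][(2S)-oxiran-2-yl]methanol
Conditions: Ti(OiPr)4 (0.2 equiv), D-(−)-diisopropyl tartrate (0.24 equiv), t-BuOOH (0.45 equiv), 4 Å sieves, CH2Cl2, −20 °C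
Reagents that add atoms: tert-butyl hydroperoxide, CC(C)(C)OO
Why: In this Sharpless kinetic resolution the catalyst formed from Ti(OiPr)4 and the tartrate should epoxidise the (S)-carbinol much faster than its enantiomer and erythro-selectively, so the carbinol centre is selected and the new epoxide centre is set by the tartrate while the (R)-carbinol stays behind.

Step 4
Reactants: 5 (R)-[3,4-bis(benzyloxy)phenyl][(2S)-oxiran-2-yl]methanol
Product: 6 tert-butyl{(R)-[3,4-bis(benzyloxy)phenyl][(2S)-oxiran-2-yl]methoxy}dimethylsilane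
Conditions: TBSCl, imidazole, DMF, rt
Reagents that add atoms: tert-butyldimethylsilyl chloride, CC(C)(C)[Si](C)(C)Cl
Why: Imidazole-promoted O-silylation should mask the benzylic hydroxyl under conditions that leave the epoxide untouched.

Step 5
Reactants: 2 1,3-bis(benzyloxy)-5-fluorobenzene; 6 tert-butyl{(R)-[3,4-bis(benzyloxy)phenyl][(2S)-oxiran-2-yl]methoxy}dimethylsilane
Product: 8 (1R,2S)-1-[3,4-bis(benzyloxy)phenyl]-3-[2,4-bis(benzyloxy)-6-fluorophenyl]-1-[(tert-butyldimethylsilyl)oxy]propan-2-ol, via aryllithium 7 (not isolated)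
Conditions: n-BuLi, THF, −78 °C; then 6, BF3·OEt2, −78 °C
Reagents that add atoms: none
Why: In this directed ortho-metalation, fluorine and benzyloxy together acidify the C–H between them, and the aryllithium should open the BF3-activated epoxide by SN2 attack at the terminal CH2 (cold enough to avoid LiF loss to an aryne), so neither stereocentre is touched.

Step 6
Reactants: 8 (1R,2S)-1-[3,4-bis(benzyloxy)phenyl]-3-[2,4-bis(benzyloxy)-6-fluorophenyl]-1-[(tert-butyldimethylsilyl)oxy]propan-2-ol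
Product: 9 (1R,2S)-2-(benzyloxy)-1-[3,4-bis(benzyloxy)phenyl]-3-[2,4-bis(benzyloxy)-6-fluorophenyl]-1-[(tert-butyldimethylsilyl)oxy]propane
Conditions: 2-benzyloxy-1-methylpyridinium triflate, MgO, PhCF3, 85 °C
Reagents that add atoms: 2-benzyloxy-1-methylpyridinium triflate, C[n+]1ccccc1OCc1ccccc1.[O-]S(=O)(=O)C(F)(F)F
Why: Neutral benzyl transfer from the pyridinium salt (SN1-type O-benzylation) avoids an alkoxide, which would invite 1,2-silyl migration or five-membered-ring SNAr at the C–F carbon.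

Step 7
Reactants: 9 (1R,2S)-2-(benzyloxy)-1-[3,4-bis(benzyloxy)phenyl]-3-[2,4-bis(benzyloxy)-6-fluorophenyl]-1-[(tert-butyldimethylsilyl)oxy]propane
Product: 10 (1R,2S)-2-(benzyloxy)-1-[3,4-bis(benzyloxy)phenyl]-3-[2,4-bis(benzyloxy)-6-fluorophenyl]propan-1-ol
Conditions: Bu4NF, THF, 0 °C → rt
Reagents that add atoms: none
Why: Fluoride-mediated Si–O cleavage should free the benzylic hydroxyl without affecting the benzyl ethers or the aryl fluoride.

Step 8
Reactants: 10 (1R,2S)-2-(benzyloxy)-1-[3,4-bis(benzyloxy)phenyl]-3-[2,4-bis(benzyloxy)-6-fluorophenyl]propan-1-ol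
Product: 12 (2R,3S)-3,5,7-tris(benzyloxy)-2-[3,4-bis(benzyloxy)phenyl]chromane (penta-O-benzyl-(+)-catechin), via potassium alkoxide 11 (not isolated)
Conditions: KH, THF–DMF (4:1), 0 °C → rt
Reagents that add atoms: none
Why: KH converts the C2 hydroxyl into alkoxide 11, which adds to the fluorine-bearing C8a and expels fluoride by addition–elimination through a Meisenheimer-type adduct whose charge lies on C8, C6 and C4a, none of which carries a donor oxygen. The closest known reaction type is the intramolecular SNAr etherification of an alkoxide with an ortho-fluoroaryl group, used for pyran annulation in de novo flavan-3-ol synthesis. The one ring formed, ring C of the catechin unit (O1–C2–C3–C4–C4a–C8a), closes in a 6-exo mode by attack on the sp2 carbon C8a. No new stereocentre is created: C2 and C3 keep the configuration from step 3 because the C2–O bond is never broken, so the erythro alcohol should give the 2,3-trans chroman without the C2 epimerisation that accompanies cationic closures. The step needs O-2 to react instead of O-3 and C8a instead of any other ring carbon; O-3 is blocked as its benzyl ether, so no five-membered dihydrobenzofuran can form, and fluorine marks C8a as the only carbon with a leaving group. Loss of fluoride also turns the fluoroarene into the 5,7-dioxygenated chroman whose C8 is the nucleophile for step 19.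

Step 9
Reactants: 13 (−)-epicatechin
Product: 14 5,7,3',4'-tetra-O-benzyl-(−)-epicatechin
Conditions: BnBr, K2CO3, DMF, 0 °C → rt
Reagents that add atoms: benzyl bromide, BrCc1ccccc1
Why: Williamson etherification under carbonate conditions should alkylate the four phenols and leave the secondary alcohol free.

Step 10
Reactants: 14 5,7,3',4'-tetra-O-benzyl-(−)-epicatechin
Product: 15 3,5,7,3',4'-penta-O-benzyl-(−)-epicatechin
Conditions: NaH, BnBr, DMF, 0 °C → rt
Reagents that add atoms: benzyl bromide, BrCc1ccccc1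
Why: Williamson etherification through the sodium alkoxide protects O-3, and with no free phenol left there is no quinone-methide pathway for C2 epimerisation.

Step 11
Reactants: 15 3,5,7,3',4'-penta-O-benzyl-(−)-epicatechin
Product: 17 (2R,3R,4S)-3,5,7-tris(benzyloxy)-2-[3,4-bis(benzyloxy)phenyl]-4-(2-ethoxyethoxy)chromane (4β ether), via C4 carbocation hydroquinolate salt 16 (not isolated)
Conditions: DDQ, 2-ethoxyethanol, CH2Cl2, rt
Reagents that add atoms: 2-ethoxyethanol, CCOCCO
Why: DDQ-mediated benzylic C–H oxidation removes hydride from C4 to give ion pair 16, and the alcohol should add to its cation on the face trans to the 3-benzyloxy group, setting the 4β configuration.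

Step 12
Reactants: 17 4β-(2-ethoxyethoxy)-penta-O-benzylepicatechin; 15 3,5,7,3',4'-penta-O-benzyl-(−)-epicatechin
Product: 19 penta-O-benzylepicatechin-(4β→8)-penta-O-benzylepicatechin, via C4 carbocation triflate salt 18 (not isolated)
Conditions: TMSOTf (0.2 equiv), 15 (4 equiv), CH2Cl2, −78 °C
Reagents that add atoms: none
Why: In this Friedel–Crafts-type interflavan coupling TMSOTf silylates and ionises the C4 ether to the flavan-4-ylium triflate 18, and C8 of excess 15 (flanked by O1 and the 7-oxygen, para to the 5-oxygen) should attack trans to 3-OBn to give the 4β→8 bond while the released acid regenerates the silyl triflate.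

Step 13
Reactants: 19 penta-O-benzylepicatechin-(4β→8)-penta-O-benzylepicatechin
Product: 21 4β-hydroxy derivative of 19 at the lower unit (lower unit 2R,3R,4S), via lower-unit C4 carbocation hydroquinolate salt 20 (not isolated)
Conditions: DDQ, CH2Cl2–H2O (20:1), rt
Reagents that add atoms: water, O
Why: DDQ benzylic oxidation should occur at the only benzylic CH2 (C4 of the lower unit, attached to the most electron-rich ring) and water should trap the cation of ion pair 20 trans to 3-OBn, while the tertiary C4–H of the upper unit is shielded between two ortho-disubstituted rings.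

Step 14
Reactants: 21 lower-unit 4β-alcohol of the dimer
Product: 22 penta-O-benzylepicatechin-(4β→8)-penta-O-benzylepicatechin-4-one (lower unit 2R,3S)
Conditions: Dess–Martin periodinane, CH2Cl2, rt
Reagents that add atoms: none
Why: Dess–Martin oxidation converts the secondary benzylic alcohol into the aryl ketone under non-basic conditions that should not epimerise the adjacent C3.

Step 15
Reactants: 22 dimer 4-ketone
Product: 23 5-hydroxy dimer 4-ketone (5-O-debenzylated lower unit)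
Conditions: MgBr2·OEt2, toluene–Et2O, rt → 50 °C
Reagents that add atoms: none
Why: In this chelation-controlled debenzylation magnesium bridges the C4 carbonyl and the peri 5-benzyloxy oxygen, so bromide should cleave only this one of the ten benzyl ethers.

Step 16
Reactants: 23 5-hydroxy dimer 4-ketone
Product: 24 5-trifluoromethanesulfonyloxy dimer 4-ketone
Conditions: Tf2O, pyridine, CH2Cl2, 0 °C
Reagents that add atoms: trifluoromethanesulfonic anhydride, O=S(=O)(OS(=O)(=O)C(F)(F)F)C(F)(F)F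
Why: O-Sulfonylation of the only free hydroxyl, the hydrogen-bonded 5-phenol, should give the aryl triflate.

Step 17
Reactants: 24 5-triflate dimer 4-ketone
Product: 25 penta-O-benzylepicatechin-(4β→8)-3,7,3',4'-tetra-O-benzyl-5-deoxyepicatechin-4-one (lower unit 2R,3S)
Conditions: Pd(OAc)2, dppp, HCO2H, Et3N, DMF, 50 °C
Reagents that add atoms: none
Why: Palladium-catalysed formate reduction of the aryl triflate (oxidative addition accelerated by the ortho carbonyl, decarboxylation of formate, C–H reductive elimination) should replace the C5 oxygen by hydrogen in a buffered medium that is mild toward C3.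

Step 18
Reactants: 25 5-deoxy dimer 4-ketone
Product: 26 penta-O-benzylepicatechin-(4β→8)-3,7,3',4'-tetra-O-benzyl-4α-hydroxy-5-deoxyepicatechin (lower unit 2R,3R,4R)
Conditions: NaBH4, THF–MeOH, 0 °C
Reagents that add atoms: none
Why: Hydride reduction of the aryl ketone, expected from the face opposite the axial 3-benzyloxy group, should give the C4 alcohol that serves as leaving group.

Step 19
Reactants: 26 dimer 4-alcohol; 12 penta-O-benzyl-(+)-catechin
Product: 28 tetradeca-O-benzyl-epicatechin-(4β→8)-epifisetinidol-(4β→8)-catechin, via C4 carbocation hydroxytrifluoroborate salt 27 (not isolated)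
Conditions: BF3·OEt2, 12 (4 equiv), CH2Cl2, −78 → −20 °C
Reagents that add atoms: none
Why: In this Friedel–Crafts-type interflavan coupling BF3 ionises the C4 hydroxyl to the cation of ion pair 27 (stabilised by O1 and the para 7-oxygen), and C8 of excess 12 should attack trans to 3-OBn to set the second 4β→8 bond.

Step 20
Reactants: 28 tetradeca-O-benzyl trimer
Product: 29 epicatechin-(4β→8)-epifisetinidol-(4β→8)-catechin (target)
Conditions: H2 (1 atm), Pd(OH)2/C, THF–MeOH–H2O, rt
Reagents that add atoms: none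
Why: Catalytic hydrogenolysis under neutral conditions, as commonly applied to benzylated proanthocyanidins, should cleave all fourteen O-benzyl bonds and leave the interflavan and pyran bonds intact.

**Compound list**

1 | 1,3,5-trifluorobenzene | Fc1cc(F)cc(F)c1 | starting material
2 | 1,3-bis(benzyloxy)-5-fluorobenzene | Fc1cc(OCc2ccccc2)cc(OCc2ccccc2)c1 | intermediate
3 | 3,4-bis(benzyloxy)benzaldehyde | O=Cc1ccc(OCc2ccccc2)c(OCc2ccccc2)c1 | starting material
4 | rac-1-[3,4-bis(benzyloxy)phenyl]prop-2-en-1-ol | OC(C=C)c1ccc(OCc2ccccc2)c(OCc2ccccc2)c1 | intermediate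
5 | (R)-[3,4-bis(benzyloxy)phenyl][(2S)-oxiran-2-yl]methanol | O[C@H](c1ccc(OCc2ccccc2)c(OCc2ccccc2)c1)[C@@H]1CO1 | intermediate
6 | tert-butyl{(R)-[3,4-bis(benzyloxy)phenyl][(2S)-oxiran-2-yl]methoxy}dimethylsilane | CC(C)(C)[Si](C)(C)O[C@H](c1ccc(OCc2ccccc2)c(OCc2ccccc2)c1)[C@@H]1CO1 | intermediate
7 | 2,4-bis(benzyloxy)-6-fluorophenyllithium | [Li]c1c(F)cc(OCc2ccccc2)cc1OCc1ccccc1 | intermediate
8 | (1R,2S)-1-[3,4-bis(benzyloxy)phenyl]-3-[2,4-bis(benzyloxy)-6-fluorophenyl]-1-[(tert-butyldimethylsilyl)oxy]propan-2-ol | CC(C)(C)[Si](C)(C)O[C@H](c1ccc(OCc2ccccc2)c(OCc2ccccc2)c1)[C@@H](O)Cc1c(F)cc(OCc2ccccc2)cc1OCc1ccccc1 | intermediate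
9 | (1R,2S)-2-(benzyloxy)-1-[3,4-bis(benzyloxy)phenyl]-3-[2,4-bis(benzyloxy)-6-fluorophenyl]-1-[(tert-butyldimethylsilyl)oxy]propane | CC(C)(C)[Si](C)(C)O[C@H](c1ccc(OCc2ccccc2)c(OCc2ccccc2)c1)[C@@H](OCc1ccccc1)Cc1c(F)cc(OCc2ccccc2)cc1OCc1ccccc1 | intermediate
10 | (1R,2S)-2-(benzyloxy)-1-[3,4-bis(benzyloxy)phenyl]-3-[2,4-bis(benzyloxy)-6-fluorophenyl]propan-1-ol | O[C@H](c1ccc(OCc2ccccc2)c(OCc2ccccc2)c1)[C@@H](OCc1ccccc1)Cc1c(F)cc(OCc2ccccc2)cc1OCc1ccccc1 | intermediate
11 | potassium (1R,2S)-2-(benzyloxy)-1-[3,4-bis(benzyloxy)phenyl]-3-[2,4-bis(benzyloxy)-6-fluorophenyl]propan-1-olate | [K+].[O-][C@H](c1ccc(OCc2ccccc2)c(OCc2ccccc2)c1)[C@@H](OCc1ccccc1)Cc1c(F)cc(OCc2ccccc2)cc1OCc1ccccc1 | intermediate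
12 | (2R,3S)-3,5,7-tris(benzyloxy)-2-[3,4-bis(benzyloxy)phenyl]chromane (penta-O-benzyl-(+)-catechin) | c1ccccc1COc1cc(OCc2ccccc2)c2c(c1)O[C@H](c1ccc(OCc3ccccc3)c(OCc3ccccc3)c1)[C@@H](OCc1ccccc1)C2 | intermediate
13 | (−)-epicatechin, (2R,3R)-2-(3,4-dihydroxyphenyl)chromane-3,5,7-triol | Oc1cc(O)c2c(c1)O[C@H](c1ccc(O)c(O)c1)[C@H](O)C2 | starting material
14 | 5,7,3',4'-tetra-O-benzyl-(−)-epicatechin | c1ccccc1COc1cc(OCc2ccccc2)c2c(c1)O[C@H](c1ccc(OCc3ccccc3)c(OCc3ccccc3)c1)[C@H](O)C2 | intermediate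
15 | 3,5,7,3',4'-penta-O-benzyl-(−)-epicatechin | c1ccccc1COc1cc(OCc2ccccc2)c2c(c1)O[C@H](c1ccc(OCc3ccccc3)c(OCc3ccccc3)c1)[C@H](OCc1ccccc1)C2 | intermediate
16 | penta-O-benzylepicatechin C4 carbocation as its 2,3-dichloro-5,6-dicyano-4-hydroxyphenolate salt | c1ccccc1COc1cc(OCc2ccccc2)c2c(c1)O[C@H](c1ccc(OCc3ccccc3)c(OCc3ccccc3)c1)[C@H](OCc1ccccc1)[CH+]2.[O-]c1c(Cl)c(Cl)c(O)c(C#N)c1C#N | intermediate
17 | (2R,3R,4S)-3,5,7-tris(benzyloxy)-2-[3,4-bis(benzyloxy)phenyl]-4-(2-ethoxyethoxy)chromane | c1ccccc1COc1cc(OCc2ccccc2)c2c(c1)O[C@H](c1ccc(OCc3ccccc3)c(OCc3ccccc3)c1)[C@H](OCc1ccccc1)[C@H]2OCCOCC | intermediate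
18 | penta-O-benzylepicatechin C4 carbocation as its trifluoromethanesulfonate salt | c1ccccc1COc1cc(OCc2ccccc2)c2c(c1)O[C@H](c1ccc(OCc3ccccc3)c(OCc3ccccc3)c1)[C@H](OCc1ccccc1)[CH+]2.[O-]S(=O)(=O)C(F)(F)F | intermediate
19 | penta-O-benzylepicatechin-(4β→8)-penta-O-benzylepicatechin | c1ccccc1COc1cc(OCc2ccccc2)c2c(c1)O[C@H](c1ccc(OCc3ccccc3)c(OCc3ccccc3)c1)[C@H](OCc1ccccc1)[C@H]2c1c(OCc2ccccc2)cc(OCc2ccccc2)c2c1O[C@H](c1ccc(OCc3ccccc3)c(OCc3ccccc3)c1)[C@H](OCc1ccccc1)C2 | intermediate
20 | C4 carbocation of the lower unit of 19 as its 2,3-dichloro-5,6-dicyano-4-hydroxyphenolate salt | c1ccccc1COc1cc(OCc2ccccc2)c2c(c1)O[C@H](c1ccc(OCc3ccccc3)c(OCc3ccccc3)c1)[C@H](OCc1ccccc1)[C@H]2c1c(OCc2ccccc2)cc(OCc2ccccc2)c2c1O[C@H](c1ccc(OCc3ccccc3)c(OCc3ccccc3)c1)[C@H](OCc1ccccc1)[CH+]2.[O-]c1c(Cl)c(Cl)c(O)c(C#N)c1C#N | intermediate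
21 | 19 carrying a 4β-hydroxyl on the lower unit | c1ccccc1COc1cc(OCc2ccccc2)c2c(c1)O[C@H](c1ccc(OCc3ccccc3)c(OCc3ccccc3)c1)[C@H](OCc1ccccc1)[C@H]2c1c(OCc2ccccc2)cc(OCc2ccccc2)c2c1O[C@H](c1ccc(OCc3ccccc3)c(OCc3ccccc3)c1)[C@H](OCc1ccccc1)[C@H]2O | intermediate
22 | penta-O-benzylepicatechin-(4β→8)-penta-O-benzylepicatechin-4-one | c1ccccc1COc1cc(OCc2ccccc2)c2c(c1)O[C@H](c1ccc(OCc3ccccc3)c(OCc3ccccc3)c1)[C@H](OCc1ccccc1)[C@H]2c1c(OCc2ccccc2)cc(OCc2ccccc2)c2c1O[C@H](c1ccc(OCc3ccccc3)c(OCc3ccccc3)c1)[C@H](OCc1ccccc1)C2=O | intermediate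
23 | 22 with free 5-hydroxyl on the ketone unit | c1ccccc1COc1cc(OCc2ccccc2)c2c(c1)O[C@H](c1ccc(OCc3ccccc3)c(OCc3ccccc3)c1)[C@H](OCc1ccccc1)[C@H]2c1c(OCc2ccccc2)cc(O)c2c1O[C@H](c1ccc(OCc3ccccc3)c(OCc3ccccc3)c1)[C@H](OCc1ccccc1)C2=O | intermediate
24 | 5-triflate of 23 | c1ccccc1COc1cc(OCc2ccccc2)c2c(c1)O[C@H](c1ccc(OCc3ccccc3)c(OCc3ccccc3)c1)[C@H](OCc1ccccc1)[C@H]2c1c(OCc2ccccc2)cc(OS(=O)(=O)C(F)(F)F)c2c1O[C@H](c1ccc(OCc3ccccc3)c(OCc3ccccc3)c1)[C@H](OCc1ccccc1)C2=O | intermediate
25 | penta-O-benzylepicatechin-(4β→8)-3,7,3',4'-tetra-O-benzyl-5-deoxyepicatechin-4-one | c1ccccc1COc1cc(OCc2ccccc2)c2c(c1)O[C@H](c1ccc(OCc3ccccc3)c(OCc3ccccc3)c1)[C@H](OCc1ccccc1)[C@H]2c1c(OCc2ccccc2)ccc2c1O[C@H](c1ccc(OCc3ccccc3)c(OCc3ccccc3)c1)[C@H](OCc1ccccc1)C2=O | intermediate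
26 | penta-O-benzylepicatechin-(4β→8)-3,7,3',4'-tetra-O-benzyl-4α-hydroxy-5-deoxyepicatechin | c1ccccc1COc1cc(OCc2ccccc2)c2c(c1)O[C@H](c1ccc(OCc3ccccc3)c(OCc3ccccc3)c1)[C@H](OCc1ccccc1)[C@H]2c1c(OCc2ccccc2)ccc2c1O[C@H](c1ccc(OCc3ccccc3)c(OCc3ccccc3)c1)[C@H](OCc1ccccc1)[C@@H]2O | intermediate
27 | C4 carbocation of the 5-deoxy unit of 26 as its hydroxytrifluoroborate salt | c1ccccc1COc1cc(OCc2ccccc2)c2c(c1)O[C@H](c1ccc(OCc3ccccc3)c(OCc3ccccc3)c1)[C@H](OCc1ccccc1)[C@H]2c1c(OCc2ccccc2)ccc2c1O[C@H](c1ccc(OCc3ccccc3)c(OCc3ccccc3)c1)[C@H](OCc1ccccc1)[CH+]2.O[B-](F)(F)F | intermediate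
28 | tetradeca-O-benzyl-epicatechin-(4β→8)-epifisetinidol-(4β→8)-catechin | c1ccccc1COc1cc(OCc2ccccc2)c2c(c1)O[C@H](c1ccc(OCc3ccccc3)c(OCc3ccccc3)c1)[C@H](OCc1ccccc1)[C@H]2c1c(OCc2ccccc2)ccc2c1O[C@H](c1ccc(OCc3ccccc3)c(OCc3ccccc3)c1)[C@H](OCc1ccccc1)[C@H]2c1c(OCc2ccccc2)cc(OCc2ccccc2)c2c1O[C@H](c1ccc(OCc3ccccc3)c(OCc3ccccc3)c1)[C@@H](OCc1ccccc1)C2 | intermediate
29 | epicatechin-(4β→8)-epifisetinidol-(4β→8)-catechin | Oc1cc(O)c2c(c1)O[C@H](c1ccc(O)c(O)c1)[C@H](O)[C@H]2c1c(O)ccc2c1O[C@H](c1ccc(O)c(O)c1)[C@H](O)[C@H]2c1c(O)cc(O)c2c1O[C@H](c1ccc(O)c(O)c1)[C@@H](O)C2 | target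

**Summary**

Total step count: 20. Longest linear sequence: 12 steps (steps 9–20, from (−)-epicatechin 13 to 29); the catechin branch (steps 2–8, then 19–20) is 9 steps.

Steps most likely to fail, with fallbacks:

Step 13. The oxidation of dimer 19 may show poor site selectivity (hydride abstraction at the doubly benzylic C4–H of the upper unit) or overoxidation. The fallback installs the C4 oxygen before the units are joined and sets out from 15. DDQ/H2O should oxidise 15 to the 4β-alcohol (2R,3R,4S)-3,5,7-tris(benzyloxy)-2-[3,4-bis(benzyloxy)phenyl]chroman-4-ol F1, and Dess–Martin periodinane should convert it into (2R,3S)-3,5,7-tris(benzyloxy)-2-[3,4-bis(benzyloxy)phenyl]chroman-4-one F2. F2 in excess then serves as the C8 nucleophile toward the cation of triflate salt 18, generated from 17 by slow addition to TMSOTf in CH2Cl2 at −40 °C; the ring carbons C6 and C8 are meta to the acyl-bearing C4a and remain nucleophilic. This should give ketone 22 directly, where the route is rejoined.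

Step 19. Ionisation of the less stabilised 5-deoxy C4 position may be incomplete, and the cation of salt 27 may self-condense through the free C8 of the upper unit of a second dimer molecule. The fallback uses a bromine cap and sets out from 25. NBS (CH2Cl2, −10 °C) should brominate the only phloroglucinol-type C8–H, that of the upper unit, to give the 8-bromo ketone F3. NaBH4 should give the 8-bromo alcohol F4, and BF3·OEt2 coupling with 12 should give the 8-bromo protected trimer F5. Hydrogenolysis over Pd(OH)2/C in the presence of Et3N removes the C–Br bond together with the benzyl groups, so the route is rejoined at target 29.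

Step 8. Addition of the alkoxide to the electron-rich, unactivated C–F carbon may be sluggish, leaving time for base-induced degradation before ring closure. The fallback forms the same O1–C8a bond by palladium catalysis on a bromo analogue and sets out from 6. Commercial 1-bromo-3,5-bis(benzyloxy)benzene is iodinated with NIS to 1-bromo-2-iodo-3,5-bis(benzyloxy)benzene F6. Iodine–magnesium exchange (i-PrMgCl·LiCl, THF, −40 °C) gives [2,4-bis(benzyloxy)-6-bromophenyl]magnesium chloride F7, which should open epoxide 6 under CuI catalysis to the bromo silyl alcohol F8. Benzylation as in step 6 gives the bromo benzyl ether F9, and Bu4NF gives the bromo alcohol F10. Intramolecular Buchwald–Hartwig etherification (Pd(OAc)2, 2-(di-tert-butylphosphino)-1,1'-binaphthyl, Cs2CO3, toluene, 70 °C), which proceeds with retention at the carbinol carbon, should then give 12, where the route is rejoined.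

Further compounds
F1 | step 13 | (2R,3R,4S)-3,5,7-tris(benzyloxy)-2-[3,4-bis(benzyloxy)phenyl]chroman-4-ol | c1ccccc1COc1cc(OCc2ccccc2)c2c(c1)O[C@H](c1ccc(OCc3ccccc3)c(OCc3ccccc3)c1)[C@H](OCc1ccccc1)[C@H]2O
F2 | step 13 | (2R,3S)-3,5,7-tris(benzyloxy)-2-[3,4-bis(benzyloxy)phenyl]chroman-4-one | c1ccccc1COc1cc(OCc2ccccc2)c2c(c1)O[C@H](c1ccc(OCc3ccccc3)c(OCc3ccccc3)c1)[C@H](OCc1ccccc1)C2=O
F3 | step 19 | 8-bromo derivative of ketone 25 (bromine on C8 of the upper unit) | c1ccccc1COc1cc(OCc2ccccc2)c2c(c1Br)O[C@H](c1ccc(OCc3ccccc3)c(OCc3ccccc3)c1)[C@H](OCc1ccccc1)[C@H]2c1c(OCc2ccccc2)ccc2c1O[C@H](c1ccc(OCc3ccccc3)c(OCc3ccccc3)c1)[C@H](OCc1ccccc1)C2=O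
F4 | step 19 | 8-bromo derivative of alcohol 26 | c1ccccc1COc1cc(OCc2ccccc2)c2c(c1Br)O[C@H](c1ccc(OCc3ccccc3)c(OCc3ccccc3)c1)[C@H](OCc1ccccc1)[C@H]2c1c(OCc2ccccc2)ccc2c1O[C@H](c1ccc(OCc3ccccc3)c(OCc3ccccc3)c1)[C@H](OCc1ccccc1)[C@@H]2O
F5 | step 19 | 8-bromo derivative of protected trimer 28 | c1ccccc1COc1cc(OCc2ccccc2)c2c(c1Br)O[C@H](c1ccc(OCc3ccccc3)c(OCc3ccccc3)c1)[C@H](OCc1ccccc1)[C@H]2c1c(OCc2ccccc2)ccc2c1O[C@H](c1ccc(OCc3ccccc3)c(OCc3ccccc3)c1)[C@H](OCc1ccccc1)[C@H]2c1c(OCc2ccccc2)cc(OCc2ccccc2)c2c1O[C@H](c1ccc(OCc3ccccc3)c(OCc3ccccc3)c1)[C@@H](OCc1ccccc1)C2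
F6 | step 8 | 1-bromo-2-iodo-3,5-bis(benzyloxy)benzene | Brc1cc(OCc2ccccc2)cc(OCc2ccccc2)c1I
F7 | step 8 | [2,4-bis(benzyloxy)-6-bromophenyl]magnesium chloride | Brc1cc(OCc2ccccc2)cc(OCc2ccccc2)c1[Mg]Cl
F8 | step 8 | (1R,2S)-1-[3,4-bis(benzyloxy)phenyl]-3-[2,4-bis(benzyloxy)-6-bromophenyl]-1-[(tert-butyldimethylsilyl)oxy]propan-2-ol | CC(C)(C)[Si](C)(C)O[C@H](c1ccc(OCc2ccccc2)c(OCc2ccccc2)c1)[C@@H](O)Cc1c(Br)cc(OCc2ccccc2)cc1OCc1ccccc1
F9 | step 8 | (1R,2S)-2-(benzyloxy)-1-[3,4-bis(benzyloxy)phenyl]-3-[2,4-bis(benzyloxy)-6-bromophenyl]-1-[(tert-butyldimethylsilyl)oxy]propane | CC(C)(C)[Si](C)(C)O[C@H](c1ccc(OCc2ccccc2)c(OCc2ccccc2)c1)[C@@H](OCc1ccccc1)Cc1c(Br)cc(OCc2ccccc2)cc1OCc1ccccc1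
F10 | step 8 | (1R,2S)-2-(benzyloxy)-1-[3,4-bis(benzyloxy)phenyl]-3-[2,4-bis(benzyloxy)-6-bromophenyl]propan-1-ol | O[C@H](c1ccc(OCc2ccccc2)c(OCc2ccccc2)c1)[C@@H](OCc1ccccc1)Cc1c(Br)cc(OCc2ccccc2)cc1OCc1ccccc1
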